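## Analysis of the target

The target consists of two 4-(4-hydroxyphenyl)chroman-2-one (3,4-dihydrocoumarin) units joined by the C3–C3' bond. Unit A has a phloroglucinol-type benzo ring (ring A, hydroxyls at C5 and C7, hydrogens at C6 and C8). Unit B has a fully oxygenated benzo ring (ring B, hydroxyls at C5', C6', C7' and C8'). The four contiguous stereocentres are C4 (S), C3 (R), C3' (S) and C4' (R): in each lactone the 4-aryl group is cis to the C3–C3' bond, and the two halves have mirror-image configurations. Sensitive points are the two aryl lactones (opened by bases and nucleophiles), the acidic C3–H and C3'–H (the cis arrangement is expected to be the less stable one, so base must be avoided once it is in place), and ring B, a tetrahydroxybenzene that air turns into quinones. The synthesis is hard because of the cis,cis array, the unlike relationship of the 1,4-related centres C4 and C4', and the need to tell two almost identical halves apart in an absolute sense. The strategy rests on the last point: without the oxygens at C6' and C8', rings A and B are identical, the molecule is meso and its two benzo rings are enantiotopic. The absolute configuration of the target is then only the decision which ring receives the two extra hydroxyls, and that decision is left to a chiral oxidant acting on the meso dimer at the end.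

## Retrosynthetic reasoning

Target 16 back to 15. The two benzyl–oxygen bonds on the 4-hydroxyphenyl groups are cut last. These para-substituted phenols would themselves be ortho-oxygenated by the oxidant of the key step, so they must be masked through it. Benzyl is chosen because its removal by hydrogenolysis is neutral and reducing, which suits the air-sensitive ring B.

15 back to 14. Six acetyl–oxygen bonds are cut. The acetates are not an extra protection step; they arise in the second stage of the key step. The forward reaction must hydrolyse six aryl acetates without base, so that the cis C3–H centres and the polyphenol survive.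

14 back to 12 (key disconnection). The C6'–O and C8'–O bonds of ring B are cut. This is the only place where removing two atoms makes the halves identical, so the precursor 12 is meso and needs only relative stereocontrol. Forward, a chiral pentavalent iodine oxidant must choose one of the two enantiotopic phloroglucinol rings and deliver oxygen to C6', taking that ring to the hydroxy-ortho-quinone 13. Reducing 13 and oxidising again would not add the second oxygen, because a pyrogallol is only dehydrogenated back to the quinone by such oxidants. The quinone is therefore used as an electrophile: acetate adds to C8' and the ring rearomatises as its tetraacetate in 14.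

12 back to 11. Four oxygen–silicon bonds are cut. The phloroglucinol hydroxyls must be free for the oxidant in the key step but masked during the enolate chemistry before it. Silyl ethers can be removed with acidic fluoride, which leaves the cis centres, the lactones and the benzyl ethers alone.

11 back to 9. This is a stereochemical disconnection at the two C3–H bonds: the cis,cis dimer 11 is traced to the trans,trans dimer 9 through the bis-enolate 10. It is made here because the bond-forming step places the new C3–C3' bond trans to each aryl group, whereas protonation of an enolate from the face away from the aryl gives cis. The gain is that the configuration at C3 and C3' is separated from the C–C bond formation; only the unlike C4/C4' pairing has to be correct in 9.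

9 back to 7. The central C3–C3' bond is cut into two identical halves, so that two molecules of 7 are joined by oxidative dimerisation of the enolate 8. Cutting here uses the symmetry fully and needs one monomer. A two-fold arylation at C4 and C4' of a preformed C3–C3' backbone would face the same pairing problem under strongly acidic conditions. The forward step must form a hindered bond; the unlike (meso) pairing of the racemic monomer is not controlled and must be separated from the like pairing.

7 back to 6. Two oxygen–silicon bonds are cut; the silylation protects the phenols against base and oxidant.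

6 back to 1, 2 and 3. The C4–C4a bond, the C3–C4 bond and the O1–C2 bond are cut. Aldehyde 2 supplies C4 with its aryl group, 3 supplies C2 and C3, and 1 supplies ring A. The forward reaction is a three-component annulation through 4 and 5 under mild basic conditions that the benzyl ether tolerates.

## Alternatives that were turned down

Alternative 1: Ring B is built instead of oxidised. The disconnection cuts the C4a'–C5' bond and takes the benzo ring B back to a squarate-derived four-membered ring bearing an alkynyl group. The cyclobutenone A1 carries the whole open C4–C3–C3'–C4' chain, with ring A as a trimethoxyphenyl group and the carboxyls as tert-butyl esters. On heating, four-electron ring opening gives an alkynylketene whose ketene carbon (C5') bonds to the alkyne carbon C4a', and the dimethoxybenzoquinone A2 results (Moore cyclisation).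
- For it: this ring closure is well established, the oxygens of ring B are placed by construction, and the two halves differ from the start. No enantiotopic groups have to be distinguished, and on that point it is stronger than the chosen route.
- Against it: in A2, C8a' still bears hydrogen, so the lactone oxygen O1' must be introduced later by a C–H oxygenation of the quinone. The four stereocentres must each be set on an open chain. C4' is benzylic and propargylic and lies next to an ester α-carbon, so the acetylide chemistry leading to A1 threatens it with epimerisation and allene formation. Seven methyl ethers and two tert-butyl esters must be removed at the end, which is hard to reconcile with the aryl lactones and the cis C3–H centres.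
- Comparison: the chosen route reaches its precursor in five steps and confines the uncertainty to one step; its price is a selectivity problem that alternative 1 does not have.

Alternative 2: The C3–C3' bond is made together with a temporary C4–C4' bond by (2+2) photocycloaddition. The substrate is the propylene-tethered bis(4-arylcoumarin) A3, in which the two different coumarin halves are joined through a three-carbon bridge between the para oxygens of their 4-aryl groups. Irradiation of A3 with a chiral oxazaborolidine–AlBr3 Lewis acid on one lactone carbonyl should give the syn head-to-head cyclobutane A4.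
- For it: Lewis-acid-mediated enantioselective photocycloadditions of coumarins are known, the unsymmetrical skeleton comes from two easily made halves, and C3/C3' emerge cis on the four-membered ring, which is the unlike relationship of the target. The absolute configuration would be set by a reaction type with precedent, which the chosen route cannot claim.
- Against it: the 4-aryl-substituted double bonds of A3 are poor partners (a bond between two quaternary, aryl-bearing carbons must form), and the tether closes a large ring. The C4–C4' bond of A4 must then be broken and replaced by two C–H bonds. In A4 each 4-aryl group is trans to the C3–C3' bond, so both hydrogens would have to enter with inversion; reductive cleavage of a bis-benzylic bond runs through benzylic radicals or anions that offer no such control. Eight methyl ethers and the tether must also be cleaved.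
- Comparison: the chosen route needs no C–C scission and sets the cis arrangement by a separate, controllable protonation.

Alternative 3: Both lactone rings and both carbonyl carbons are introduced at once. C2 and C2' are removed as carbon monoxide and the O1–C2, O1'–C2', C2–C3 and C2'–C3' bonds are cut, leaving the bis-phenol alkyne A5 with the C3≡C3' triple bond between the doubly benzylic C4 and C4'. PdI2/KI under CO with O2 as oxidant should add two acyl groups syn across the alkyne of A5 while the phenols close the lactones, giving the bis-lactone A6 with a C3=C3' double bond and cis carbonyls.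
- For it: four bonds and two rings form in one step, the most convergent of all. With an unlike C4/C4' pair, the syn addition places both 4-aryl groups on one face of the alkene, so syn hydrogenation from the free face would give the cis,cis array directly. That is a more direct answer to the cis problem than kinetic protonation.
- Against it: with ortho-propargyl phenols such as A5 this catalyst system is known to favour attack of the phenol oxygen on the coordinated alkyne, which closes a furan ring instead of the lactone. The unlike C4/C4' pair must be made by two separate enantioselective steps and kept intact at configurationally labile carbons. A6 can lose the C4 stereocentre by migration of the double bond into the lactone ring. Hydrogenation of a tetrasubstituted alkene flanked by two diarylmethyl groups is doubtful, and eight methyl ethers remain.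
- Comparison: the chosen route makes C4 and C4' only as a racemic monomer and needs no enantioselective step before the end.

Key step: step 6

Remark on the chemistry: which enantiomer of the valine-derived oxidant is matched to the (3'S,4'R) half cannot be predicted; the reagent can be made from L- or D-valine, and the one that proves to furnish 14 is used.

Remark on the chemistry: the oxidant of step 6 is not commercial; it is prepared beforehand from 2-iodobenzoyl chloride and valine methyl ester (amide formation), then oxidised at iodine with dimethyldioxirane, and this reagent preparation is not counted among the steps.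

## Route

Step 1
Reactants: 1 phloroglucinol; 2 4-(benzyloxy)benzaldehyde; 3 Meldrum's acid
Product: 6 rac-4-[4-(benzyloxy)phenyl]-5,7-dihydroxychroman-2-one, via arylidene Meldrum's acid 4 (not isolated), via lactone acid 5 (not isolated)
Conditions: pyridine, 90 °C; 1 in excess (3 equiv)
Reagents that add atoms: none
Why: Knoevenagel condensation of 2 with 3 gives 4, phloroglucinol adds through carbon (Friedel–Crafts-type Michael addition), the ortho hydroxyl opens the dioxanedione with loss of acetone to give 5, and 5 decarboxylates, a known three-component dihydrocoumarin annulation. C4 is formed racemic, and the excess of 1 suppresses a second annulation on the same ring.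

Step 2
Reactants: 6 rac-4-[4-(benzyloxy)phenyl]-5,7-dihydroxychroman-2-one
Product: 7 rac-4-[4-(benzyloxy)phenyl]-5,7-bis(tert-butyldimethylsilyloxy)chroman-2-one
Conditions: TBSCl, imidazole, DMF, 40 °C
Reagents that add atoms: tert-butyldimethylsilyl chloride, CC(C)(C)[Si](C)(C)Cl
Why: Standard silylation of phenols; the silyl ethers withstand the amide bases and the copper oxidant of steps 3 and 4 and are later removed by fluoride without base.

Step 3
Reactants: 7 rac-4-[4-(benzyloxy)phenyl]-5,7-bis(tert-butyldimethylsilyloxy)chroman-2-one (first molecule, the 4S enantiomer of the racemate); 7 rac-4-[4-(benzyloxy)phenyl]-5,7-bis(tert-butyldimethylsilyloxy)chroman-2-one (second molecule, the 4R enantiomer of the racemate)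
Product: 9 meso trans,trans dimer (3S,4S,3'R,4'R)-4,4'-bis[4-(benzyloxy)phenyl]-5,5',7,7'-tetrakis(tert-butyldimethylsilyloxy)-3,3'-bichromane-2,2'-dione, via lithium enolate 8 (not isolated)
Conditions: LiN(SiMe3)2, THF, −78 °C; then CuCl2, DMF/THF, −78 → −40 °C, cold quench; chromatographic separation of the meso diastereomer
Reagents that add atoms: none
Why: Oxidative enolate homocoupling joins two molecules of 7 at C3 with loss of one hydrogen from each: divalent copper oxidises 8 by one electron and the C3 radicals (or copper enolates) combine on the face away from the pseudoaxial 4-aryl group, so each new bond is trans to its aryl. A 4S and a 4R molecule pair to meso 9, which is expected beside the C2-symmetric product of like pairing and is separated from it. The C3 configurations set here are provisional, since step 4 resets them.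

Step 4
Reactants: 9 meso trans,trans dimer
Product: 11 meso cis,cis dimer (3R,4S,3'S,4'R)-4,4'-bis[4-(benzyloxy)phenyl]-5,5',7,7'-tetrakis(tert-butyldimethylsilyloxy)-3,3'-bichromane-2,2'-dione, via dilithium bis-enolate 10 (not isolated)
Conditions: LiN(iPr)2 (2.5 equiv), THF, −78 °C; then AcOH in THF, −78 °C; cold pH 5 buffer work-up
Reagents that add atoms: none
Why: Double deprotonation gives the vicinal bis-enolate, which erases C3 and C3' while C4 and C4' are untouched. Kinetic protonation then occurs on each ring from the face opposite the 4-aryl group, which allylic strain holds pseudoaxial, so each new C3–H is trans to the aryl and the C3–C3' bond cis to it. With the unlike C4/C4' pair this cis,cis isomer is meso.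

Step 5
Reactants: 11 meso cis,cis dimer (tetrasilyl ether)
Product: 12 meso (3R,4S,3'S,4'R)-4,4'-bis[4-(benzyloxy)phenyl]-5,5',7,7'-tetrahydroxy-3,3'-bichromane-2,2'-dione
Conditions: HF·pyridine, THF/pyridine, 0 °C → rt
Reagents that add atoms: none
Why: Fluoride cleavage of aryl silyl ethers; the acidic medium does not enolise the lactones, so the cis centres are not epimerised, and lactones and benzyl ethers are inert.

Step 6
Reactants: 12 meso (3R,4S,3'S,4'R)-4,4'-bis[4-(benzyloxy)phenyl]-5,5',7,7'-tetrahydroxy-3,3'-bichromane-2,2'-dione
Product: 14 (3R,4S)-5,7-diacetoxy-4-[4-(benzyloxy)phenyl]-3-{(3S,4R)-5,6,7,8-tetraacetoxy-4-[4-(benzyloxy)phenyl]-2-oxochroman-3-yl}chroman-2-one, via hydroxy-ortho-quinone 13 (not isolated)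
Conditions: methyl N-(2-iodylbenzoyl)valinate (1.0 equiv, using the enantiomer that gives 14), MeCN, −35 °C, Ar; then Ac2O, BF3·OEt2 (cat.), −35 → 0 °C
Reagents that add atoms: methyl N-(2-iodylbenzoyl)valinate (stereochemistry not shown), COC(=O)C(NC(=O)c1ccccc1I(=O)=O)C(C)C; acetic anhydride, CC(=O)OC(C)=O
Why: Proposed new method: the chiral iodyl arene exchanges a ligand for a phenolic oxygen of one phloroglucinol ring (7'-OH or 5'-OH) and transfers an oxo oxygen to the neighbouring C6' by a sigmatropic shift, the iodine going from pentavalent to monovalent as that ring becomes the hydroxy-ortho-quinone 13; the oxygen transfer is the known ortho-oxygenation of phenols to ortho-quinones by 2-iodoxybenzoic acid, and the choice between two enantiotopic aryl groups has its closest analogues in catalyst-controlled desymmetrising electrophilic substitution of bis-phenols. The quinone is not reduced back, because a second charge of a pentavalent iodine reagent would only dehydrogenate the resulting pyrogallol to the same quinone without making a C–O bond. Instead Ac2O with BF3·OEt2 adds acetate to C8', the β-carbon of the enone formed by C6'=O and C7'=C8', and aromatisation with acetylation gives the tetraacetoxy ring (Thiele–Winter acetoxylation), so one equivalent of oxidant accounts for both C–O bonds. No ring is closed and no stereocentre is formed; what is decided is which mirror-image half becomes ring B, and this turns the meso array into the single enantiomer (3R,4S,3'S,4'R). Ring selectivity must come from the reagent's stereocentre meeting C4' and C3' of opposite sense on the two halves, most plausibly when it binds at 5'-OH next to C4'. Mono-oxidation is favoured because further oxidation consumes mainly the wrong-ring product, whose remaining ring is the matched one, which should also raise the enantiomeric purity of 14. The second oxygen can only enter the oxidised ring, since that ring alone is electrophilic while the other is merely acetylated. If the first oxygen enters at C8' instead, the isomeric hydroxyquinone should take up acetate at C6' and give the same hexaacetate.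

Step 7
Reactants: 14 hexaacetate bis(benzyl ether)
Product: 15 (3R,4S)-4-[4-(benzyloxy)phenyl]-5,7-dihydroxy-3-{(3S,4R)-4-[4-(benzyloxy)phenyl]-5,6,7,8-tetrahydroxy-2-oxochroman-3-yl}chroman-2-one
Conditions: 3 M HCl, 1,4-dioxane/H2O (degassed), 50 °C, Ar; concentration from toluene/TFA
Reagents that add atoms: none
Why: Acid-catalysed hydrolysis of the six aryl acetates; acid instead of base keeps C3–H and C3'–H from epimerising and protects the polyphenol from autoxidation. Any lactone that opens recloses on concentration from acid, since six-membered lactonisation is strongly favoured by the substituents at C3 and C4.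

Step 8
Reactants: 15 hexahydroxy bis(benzyl ether)
Product: 16 (3R,4S)-5,7-dihydroxy-4-(4-hydroxyphenyl)-3-[(3S,4R)-5,6,7,8-tetrahydroxy-4-(4-hydroxyphenyl)-2-oxochroman-3-yl]chroman-2-one
Conditions: H2 (1 atm), Pd/C, EtOAc/THF, rt; filtration and evaporation under Ar
Reagents that add atoms: none
Why: Hydrogenolysis of the two benzyl aryl ethers under neutral, reducing conditions that protect ring B; no stereocentre is touched and the diarylmethine C–C bonds are not cleaved at this pressure.

## Compound list

1 | phloroglucinol (benzene-1,3,5-triol) | Oc1cc(O)cc(O)c1 | starting material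
2 | 4-(benzyloxy)benzaldehyde | O=Cc1ccc(OCc2ccccc2)cc1 | starting material
3 | Meldrum's acid (2,2-dimethyl-1,3-dioxane-4,6-dione) | CC1(C)OC(=O)CC(=O)O1 | starting material
4 | 5-[4-(benzyloxy)benzylidene]-2,2-dimethyl-1,3-dioxane-4,6-dione | CC1(C)OC(=O)C(=Cc2ccc(OCc3ccccc3)cc2)C(=O)O1 | intermediate (not isolated)
5 | rac-4-[4-(benzyloxy)phenyl]-5,7-dihydroxy-2-oxochromane-3-carboxylic acid | OC(=O)C1C(c2ccc(OCc3ccccc3)cc2)c2c(O)cc(O)cc2OC1=O | intermediate (not isolated)
6 | rac-4-[4-(benzyloxy)phenyl]-5,7-dihydroxychroman-2-one | O=C1CC(c2ccc(OCc3ccccc3)cc2)c2c(O)cc(O)cc2O1 | intermediate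
7 | rac-4-[4-(benzyloxy)phenyl]-5,7-bis(tert-butyldimethylsilyloxy)chroman-2-one | O=C1CC(c2ccc(OCc3ccccc3)cc2)c2c(O[Si](C)(C)C(C)(C)C)cc(O[Si](C)(C)C(C)(C)C)cc2O1 | intermediate
8 | lithium enolate of 7 (racemic) | [Li]OC1=CC(c2ccc(OCc3ccccc3)cc2)c2c(O[Si](C)(C)C(C)(C)C)cc(O[Si](C)(C)C(C)(C)C)cc2O1 | intermediate (not isolated)
9 | meso-(3S,4S,3'R,4'R)-4,4'-bis[4-(benzyloxy)phenyl]-5,5',7,7'-tetrakis(tert-butyldimethylsilyloxy)-3,3'-bichromane-2,2'-dione (both lactones 3,4-trans) | O=C1Oc2cc(O[Si](C)(C)C(C)(C)C)cc(O[Si](C)(C)C(C)(C)C)c2[C@H](c2ccc(OCc3ccccc3)cc2)[C@H]1[C@@H]1C(=O)Oc2cc(O[Si](C)(C)C(C)(C)C)cc(O[Si](C)(C)C(C)(C)C)c2[C@H]1c1ccc(OCc2ccccc2)cc1 | intermediate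
10 | dilithium bis-enolate of 9 (C4 and C4' unchanged) | [Li]OC1Oc2cc(O[Si](C)(C)C(C)(C)C)cc(O[Si](C)(C)C(C)(C)C)c2[C@H](c2ccc(OCc3ccccc3)cc2)C=1C1=C(O[Li])Oc2cc(O[Si](C)(C)C(C)(C)C)cc(O[Si](C)(C)C(C)(C)C)c2[C@H]1c1ccc(OCc2ccccc2)cc1 | intermediate (not isolated)
11 | meso-(3R,4S,3'S,4'R)-4,4'-bis[4-(benzyloxy)phenyl]-5,5',7,7'-tetrakis(tert-butyldimethylsilyloxy)-3,3'-bichromane-2,2'-dione (both lactones 3,4-cis) | O=C1Oc2cc(O[Si](C)(C)C(C)(C)C)cc(O[Si](C)(C)C(C)(C)C)c2[C@H](c2ccc(OCc3ccccc3)cc2)[C@@H]1[C@H]1C(=O)Oc2cc(O[Si](C)(C)C(C)(C)C)cc(O[Si](C)(C)C(C)(C)C)c2[C@H]1c1ccc(OCc2ccccc2)cc1 | intermediate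
12 | meso-(3R,4S,3'S,4'R)-4,4'-bis[4-(benzyloxy)phenyl]-5,5',7,7'-tetrahydroxy-3,3'-bichromane-2,2'-dione | O=C1Oc2cc(O)cc(O)c2[C@H](c2ccc(OCc3ccccc3)cc2)[C@@H]1[C@H]1C(=O)Oc2cc(O)cc(O)c2[C@H]1c1ccc(OCc2ccccc2)cc1 | intermediate
13 | (3R,4S)-4-[4-(benzyloxy)phenyl]-3-{(3S,4R)-4-[4-(benzyloxy)phenyl]-7-hydroxy-2,5,6-trioxo-3,4,5,6-tetrahydro-2H-chromen-3-yl}-5,7-dihydroxychroman-2-one (7'-hydroxy-5',6'-quinone, in equilibrium with its 5'-hydroxy-6',7'-quinone tautomer) | O=C1Oc2cc(O)cc(O)c2[C@H](c2ccc(OCc3ccccc3)cc2)[C@@H]1[C@H]1C(=O)OC=2C=C(O)C(=O)C(=O)C=2[C@H]1c1ccc(OCc2ccccc2)cc1 | intermediate (not isolated)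
14 | (3R,4S)-5,7-diacetoxy-4-[4-(benzyloxy)phenyl]-3-{(3S,4R)-5,6,7,8-tetraacetoxy-4-[4-(benzyloxy)phenyl]-2-oxochroman-3-yl}chroman-2-one | O=C1Oc2cc(OC(C)=O)cc(OC(C)=O)c2[C@H](c2ccc(OCc3ccccc3)cc2)[C@@H]1[C@H]1C(=O)Oc2c(OC(C)=O)c(OC(C)=O)c(OC(C)=O)c(OC(C)=O)c2[C@H]1c1ccc(OCc2ccccc2)cc1 | intermediate
15 | (3R,4S)-4-[4-(benzyloxy)phenyl]-5,7-dihydroxy-3-{(3S,4R)-4-[4-(benzyloxy)phenyl]-5,6,7,8-tetrahydroxy-2-oxochroman-3-yl}chroman-2-one | O=C1Oc2cc(O)cc(O)c2[C@H](c2ccc(OCc3ccccc3)cc2)[C@@H]1[C@H]1C(=O)Oc2c(O)c(O)c(O)c(O)c2[C@H]1c1ccc(OCc2ccccc2)cc1 | intermediate
16 | (3R,4S)-5,7-dihydroxy-4-(4-hydroxyphenyl)-3-[(3S,4R)-5,6,7,8-tetrahydroxy-4-(4-hydroxyphenyl)-2-oxochroman-3-yl]chroman-2-one | O=C1Oc2cc(O)cc(O)c2[C@H](c2ccc(O)cc2)[C@@H]1[C@H]1C(=O)Oc2c(O)c(O)c(O)c(O)c2[C@H]1c1ccc(O)cc1 | target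

## Step count and the least certain steps

Total step count: 8. Longest linear sequence: 8 steps (from 1, 2 and 3 to 16).

Step 6 (key step, proposed new method). The most likely failure is insufficient discrimination between the two enantiotopic rings, because C4' and C3', which distinguish them, are remote from the 7'-hydroxyl where the reagent binds most easily. A second failure mode is attack of the still unoxidised phloroglucinol ring on the quinone before acetylation sets in. Partial exchange of benzyl for acetyl on the 4-aryl oxygens during the acidic second stage would not matter, since steps 7 and 8 together remove both groups. The fallback sets out from 12 and uses known chemistry only. Oxidation with achiral 2-iodoxybenzoic acid in DMF at low temperature attacks both rings alike and gives 13 together with the mirror-image hydroxy-ortho-quinone F1. Thiele–Winter acetoxylation as in step 6 then gives 14 together with the enantiomeric hexaacetate F2. The two stable hexaacetates are separated by preparative chromatography on a chiral stationary phase, and the route is rejoined at 14.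

Step 3. The bond between two hindered C3 centres may form poorly, and the aryl-ester enolate may fragment to a ketene phenoxide on warming. Even when the coupling works, the unlike and like pairing of the racemic enolate is not controlled, so at best about half the dimer is the meso diastereomer. The fallback sets out from 2 and 1 and avoids making the C3–C3' bond. Diethyl succinate, which already contains it, is condensed twice with 2 (Stobbe condensation, KOtBu, then saponification) to the (2E,3E)-bis(arylidene)succinic acid F3. Acid-mediated two-fold conjugate Friedel–Crafts addition of 1 with lactonisation (BF3·OEt2, dioxane) gives, after separation from the like isomer, the unlike tetraol dimer F4. Silylation as in step 2 returns to the route at 9. The configuration at C3 and C3' of F4 is of no consequence, because step 4 resets it.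

Step 4. Incomplete formation of the hindered dianion, ketene fragmentation of the enolate, or partial equilibration toward the trans isomers during the quench would all erode the cis,cis selectivity. The fallback sets out from 9 and separates enolisation from proton transfer. Deprotonation with LiN(iPr)2 in the presence of Me3SiCl traps each enolate as it forms and gives the neutral bis(trimethylsilyl ketene acetal) F5, isolated by non-aqueous work-up. HF·pyridine at −78 °C → rt then protonates C3 and C3' irreversibly from the face opposite the aryl groups in a medium without base and cleaves the four aryl silyl ethers in the same operation. This returns to the route at 12.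

Step 7. Hydrolysis of six aryl acetates may be slow enough that lactone opening, oxidation of ring B by traces of air or loss of material in aqueous work-up compete. The fallback sets out from 14 and accepts ring opening instead of avoiding it. HCl in degassed MeOH removes the acetates as methyl acetate and deliberately opens both lactones to the ring-opened dimethyl ester F6, in which C3 and C3' are ordinary ester α-carbons under acid. Warming in toluene with TFA recloses both six-membered lactones with loss of methanol and returns to the route at 15.

## Further compounds

F1 | step 6 | mirror-image hydroxy-ortho-quinone (enantiomer of 13, ring A oxidised; not isolated) | O=C1Oc2cc(O)cc(O)c2[C@@H](c2ccc(OCc3ccccc3)cc2)[C@H]1[C@@H]1C(=O)OC=2C=C(O)C(=O)C(=O)C=2[C@@H]1c1ccc(OCc2ccccc2)cc1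
F2 | step 6 | enantiomeric hexaacetate (enantiomer of 14) | O=C1Oc2cc(OC(C)=O)cc(OC(C)=O)c2[C@@H](c2ccc(OCc3ccccc3)cc2)[C@H]1[C@@H]1C(=O)Oc2c(OC(C)=O)c(OC(C)=O)c(OC(C)=O)c(OC(C)=O)c2[C@@H]1c1ccc(OCc2ccccc2)cc1
F3 | step 3 | (2E,3E)-2,3-bis{[4-(benzyloxy)phenyl]methylidene}butanedioic acid | OC(=O)/C(=C/c1ccc(OCc2ccccc2)cc1)C(=C\c1ccc(OCc2ccccc2)cc1)/C(=O)O
F4 | step 3 | meso-(3S,4S,3'R,4'R)-4,4'-bis[4-(benzyloxy)phenyl]-5,5',7,7'-tetrahydroxy-3,3'-bichromane-2,2'-dione (unlike C4/C4', drawn 3,4-trans) | O=C1Oc2cc(O)cc(O)c2[C@H](c2ccc(OCc3ccccc3)cc2)[C@H]1[C@@H]1C(=O)Oc2cc(O)cc(O)c2[C@H]1c1ccc(OCc2ccccc2)cc1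
F5 | step 4 | bis(trimethylsilyl ketene acetal) of 9 | C[Si](C)(C)OC1Oc2cc(O[Si](C)(C)C(C)(C)C)cc(O[Si](C)(C)C(C)(C)C)c2[C@H](c2ccc(OCc3ccccc3)cc2)C=1C1=C(O[Si](C)(C)C)Oc2cc(O[Si](C)(C)C(C)(C)C)cc(O[Si](C)(C)C(C)(C)C)c2[C@H]1c1ccc(OCc2ccccc2)cc1
F6 | step 7 | dimethyl (2R,3S)-2-{(S)-[4-(benzyloxy)phenyl](2,4,6-trihydroxyphenyl)methyl}-3-{(R)-[4-(benzyloxy)phenyl](pentahydroxyphenyl)methyl}butanedioate | COC(=O)[C@H]([C@@H](c1ccc(OCc2ccccc2)cc1)c1c(O)cc(O)cc1O)[C@@H](C(=O)OC)[C@H](c1ccc(OCc2ccccc2)cc1)c1c(O)c(O)c(O)c(O)c1O
A1 | alternative 1 | 4-alkynyl-4-hydroxy-2,3-dimethoxycyclobutenone carrying the open C4–C3–C3'–C4' chain | COC1=C(OC)C(O)(C#C[C@@H](c2ccc(OC)cc2)[C@H](C(=O)OC(C)(C)C)[C@H](C(=O)OC(C)(C)C)[C@@H](c2ccc(OC)cc2)c2c(OC)cc(OC)cc2OC)C1=O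
A2 | alternative 1 | ring B as 2,3-dimethoxybenzoquinone with C8a' unsubstituted | COC1=C(OC)C(=O)C([C@@H](c2ccc(OC)cc2)[C@H](C(=O)OC(C)(C)C)[C@H](C(=O)OC(C)(C)C)[C@@H](c2ccc(OC)cc2)c2c(OC)cc(OC)cc2OC)=CC1=O
A3 | alternative 2 | propylene-tethered bis(4-arylcoumarin) | COc1cc(OC)c2c(c1)OC(=O)C=C2c1ccc(OCCCOc3ccc(cc3)C3=CC(=O)Oc4c(OC)c(OC)c(OC)c(OC)c34)cc1
A4 | alternative 2 | syn head-to-head cyclobutane photoadduct | O=C1Oc2cc(OC)cc(OC)c2[C@@]3(c2ccc(OCCCO6)cc2)[C@@H]1[C@H]1C(=O)Oc2c(OC)c(OC)c(OC)c(OC)c2[C@@]31c1ccc6cc1
A5 | alternative 3 | bis-phenol alkyne with doubly benzylic propargylic C4 and C4' | Oc1cc(OC)cc(OC)c1[C@H](c1ccc(OC)cc1)C#C[C@H](c1ccc(OC)cc1)c1c(O)c(OC)c(OC)c(OC)c1OC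
A6 | alternative 3 | bis-lactone with C3=C3' double bond, carbonyls cis | O=C1Oc2cc(OC)cc(OC)c2[C@H](c2ccc(OC)cc2)/C1=C1/C(=O)Oc2c(OC)c(OC)c(OC)c(OC)c2[C@H]1c1ccc(OC)cc1
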